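**Retrosynthetic overview**
1. The hydroquinone is freed last from its dimethyl ether (oxidative demethylation, then reduction).
2. The 1,5-diketone (C=O on one ring carbon, CH2C=O on its neighbour) comes from retro-aldol opening of a cyclobutanol in a bicyclo[3.2.0]heptane; the enone chain comes from acetylide addition to the cyclobutanone and trans-reduction, the Z-alkenyl arene chain from alkenyl Grignard opening of a terminal epoxide.
3. The bicyclo[3.2.0]heptan-6-one comes from an intramolecular ketene–alkene [2+2] cycloaddition that forms the cyclopentane, the cyclobutanone and both quaternary centres at once. The face is set by the dioxolane stereocentre of (R)-glyceraldehyde acetonide, whose carbon ends as the side-chain ketone.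
4. The ketene precursor comes from propanoic acid dianion alkylation of an iodide made by Johnson–Claisen rearrangement (E alkene) of the isopropenyl Grignard adduct of the aldehyde.
5. Ring order: cyclopentane and cyclobutanone together (step 6); the four-membered ring is cleaved again in step 17; the arene and dioxolane rings are bought.

Assumption: stereocentres that are destroyed later (a carbinol carbon, an acid α-carbon, the cyclobutanol carbon) are carried as epimer mixtures and drawn without a descriptor. The face selectivity in step 6 is predicted from a 1,3-allylic strain model, not from a known example.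

Step 1
Reactants: 1 (R)-2,2-dimethyl-1,3-dioxolane-4-carbaldehyde; 2 isopropenylmagnesium bromide
Product: 3 (1RS)-1-[(4R)-2,2-dimethyl-1,3-dioxolan-4-yl]-2-methylprop-2-en-1-ol
Conditions: THF, −78 → 0 °C; aq. NH4Cl
Reagents that add atoms: none
Why: Grignard 1,2-addition to the aldehyde gives the allylic alcohol as a mixture of carbinol epimers, which is harmless because that carbon becomes sp2 in step 2, while the bought dioxolane centre is untouched.

Step 2
Reactants: 3 (1RS)-1-[(4R)-2,2-dimethyl-1,3-dioxolan-4-yl]-2-methylprop-2-en-1-ol; 4 triethyl orthoacetate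
Product: 6 ethyl (4E)-5-[(4S)-2,2-dimethyl-1,3-dioxolan-4-yl]-4-methylpent-4-enoate, via mixed ketene acetal 5 (not isolated)
Conditions: neat 4 (6 equiv), EtCO2H (5 mol %), 140 °C, EtOH distilled off
Reagents that add atoms: none
Why: Johnson–Claisen rearrangement ([3,3]-sigmatropic) through a chair transition state with the dioxolanyl group equatorial gives the E trisubstituted alkene from either carbinol epimer and leaves the dioxolane centre intact.

Step 3
Reactants: 6 ethyl (4E)-5-[(4S)-2,2-dimethyl-1,3-dioxolan-4-yl]-4-methylpent-4-enoate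
Product: 7 (4E)-5-[(4S)-2,2-dimethyl-1,3-dioxolan-4-yl]-4-methylpent-4-en-1-ol
Conditions: LiAlH4, THF, 0 °C; H2O, aq. NaOH
Reagents that add atoms: none
Why: Hydride reduction of the ester to the primary alcohol leaves the alkene and the acetonide alone.

Step 4
Reactants: 7 (4E)-5-[(4S)-2,2-dimethyl-1,3-dioxolan-4-yl]-4-methylpent-4-en-1-ol
Product: 8 (4S)-4-[(1E)-5-iodo-2-methylpent-1-en-1-yl]-2,2-dimethyl-1,3-dioxolane
Conditions: I2, PPh3, imidazole, CH2Cl2, 0 → 25 °C
Reagents that add atoms: iodine, [I][I]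
Why: Appel-type iodination of the primary alcohol under imidazole buffering spares the acetonide.

Step 5
Reactants: 8 (4S)-4-[(1E)-5-iodo-2-methylpent-1-en-1-yl]-2,2-dimethyl-1,3-dioxolane; 9 propanoic acid
Product: 11 (2RS,6E)-7-[(4S)-2,2-dimethyl-1,3-dioxolan-4-yl]-2,6-dimethylhept-6-enoic acid, via dilithium propanoate dianion 10 (not isolated)
Conditions: 9, LiN(i-Pr)2 (2.05 equiv per 9), THF/DMPU, 0 → 40 °C; then 8, 25 °C; cold dil. HCl to pH 3
Reagents that add atoms: none
Why: Alkylation of the carboxylic acid dianion with the primary iodide installs the 2-methyl acid, and the epimeric α-centre does not matter because it becomes the ketene carbon.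

Step 6
Reactants: 11 (2RS,6E)-7-[(4S)-2,2-dimethyl-1,3-dioxolan-4-yl]-2,6-dimethylhept-6-enoic acid
Product: 14 (1R,5R,7S)-7-[(4S)-2,2-dimethyl-1,3-dioxolan-4-yl]-1,5-dimethylbicyclo[3.2.0]heptan-6-one, via acyl chloride 12 (not isolated), via ketene 13 (not isolated)
Conditions: 1-chloro-N,N,2-trimethylprop-1-en-1-amine, CH2Cl2, 0 → 25 °C; then syringe-pump addition to NEt3, toluene, 110 °C, 0.01 M
Reagents that add atoms: none
Why: NEt3 eliminates HCl from the acyl chloride to the methyl(alkyl)ketene, whose intramolecular ketene–alkene [2+2] cycloaddition (carbonyl carbon to the less substituted alkene carbon) closes the cyclopentane and the cyclobutanone together with the two methyl groups cis at the ring fusion; 1,3-allylic strain with the alkene methyl holds the dioxolane C–H in the alkene plane so the ketene is expected to add anti to the dioxolane oxygen, setting both quaternary centres R (the minor facial isomer is a diastereomer and is removed by chromatography).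

Step 7
Reactants: 14 (1R,5R,7S)-7-[(4S)-2,2-dimethyl-1,3-dioxolan-4-yl]-1,5-dimethylbicyclo[3.2.0]heptan-6-one; 15 2-methylbut-3-yn-2-ol
Product: 17 (1R,5R,7S)-7-[(4S)-2,2-dimethyl-1,3-dioxolan-4-yl]-6-(3-hydroxy-3-methylbut-1-yn-1-yl)-1,5-dimethylbicyclo[3.2.0]heptan-6-ol, via dilithiated alkynol 16 (not isolated)
Conditions: 15, n-BuLi (2 equiv per 15), THF, −78 → 0 °C; then 14, −78 → 0 °C; H2O
Reagents that add atoms: none
Why: Acetylide 1,2-addition to the strained cyclobutanone gives the tertiary propargylic alcohol, and the configuration of the new carbinol carbon is of no consequence because it becomes a ketone in step 17.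

Step 8
Reactants: 17 (1R,5R,7S)-7-[(4S)-2,2-dimethyl-1,3-dioxolan-4-yl]-6-(3-hydroxy-3-methylbut-1-yn-1-yl)-1,5-dimethylbicyclo[3.2.0]heptan-6-ol
Product: 18 (1S)-1-[(1R,5R,7S)-6-hydroxy-6-(3-hydroxy-3-methylbut-1-yn-1-yl)-1,5-dimethylbicyclo[3.2.0]heptan-7-yl]ethane-1,2-diol
Conditions: AcOH/H2O (4:1), 40 °C
Reagents that add atoms: none
Why: Acid-catalysed acetal hydrolysis frees the 1,2-diol while the tertiary propargylic alcohols, which do not ionise under these conditions, survive.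

Step 9
Reactants: 18 (1S)-1-[(1R,5R,7S)-6-hydroxy-6-(3-hydroxy-3-methylbut-1-yn-1-yl)-1,5-dimethylbicyclo[3.2.0]heptan-7-yl]ethane-1,2-diol
Product: 20 (1R,5R,7S)-6-(3-hydroxy-3-methylbut-1-yn-1-yl)-1,5-dimethyl-7-[(2S)-oxiran-2-yl]bicyclo[3.2.0]heptan-6-ol, via primary tosylate 19 (not isolated)
Conditions: NaH (4.5 equiv), 1-(4-methylbenzenesulfonyl)imidazole (1.1 equiv), THF, 0 → 25 °C
Reagents that add atoms: none
Why: Selective sulfonylation of the primary alkoxide followed by intramolecular Williamson displacement by the neighbouring secondary alkoxide gives the terminal epoxide with retention at the oxygen-bearing stereocentre.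

Step 10
Reactants: 21 4-methoxy-2-methylphenol
Product: 22 2-bromo-4-methoxy-6-methylphenol
Conditions: NBS, i-Pr2NH (10 mol %), CH2Cl2, 0 °C
Reagents that add atoms: N-bromosuccinimide, O=C1CCC(=O)N1Br
Why: Amine-catalysed electrophilic aromatic bromination goes to the only free position ortho to the phenol.

Step 11
Reactants: 22 2-bromo-4-methoxy-6-methylphenol
Product: 23 1-bromo-2,5-dimethoxy-3-methylbenzene
Conditions: MeI, K2CO3, acetone, 56 °C
Reagents that add atoms: iodomethane, IC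
Why: Williamson O-methylation of the phenoxide gives the robust dimethyl ether.

Step 12
Reactants: 24 but-2-yn-1-ol
Product: 26 (2Z)-3-iodobut-2-en-1-ol, via cyclic vinylalanate 25 (not isolated)
Conditions: NaAlH2(OCH2CH2OMe)2, Et2O, 0 → 25 °C; then I2, THF, −78 → 0 °C; aq. Na2S2O3
Reagents that add atoms: iodine, [I][I]
Why: Hydroxyl-directed trans-hydroalumination puts aluminium on the distal alkyne carbon in a five-membered alanate, and iodinolysis with retention gives the Z vinyl iodide.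

Step 13
Reactants: 26 (2Z)-3-iodobut-2-en-1-ol
Product: 27 (2Z)-1-bromo-3-iodobut-2-ene
Conditions: CBr4, PPh3, CH2Cl2, 0 °C
Reagents that add atoms: tetrabromomethane, BrC(Br)(Br)Br
Why: Appel bromination converts the allylic alcohol into the primary allylic bromide without allylic transposition or loss of alkene geometry.

Step 14
Reactants: 23 1-bromo-2,5-dimethoxy-3-methylbenzene; 27 (2Z)-1-bromo-3-iodobut-2-ene
Product: 29 1-[(2Z)-3-iodobut-2-en-1-yl]-2,5-dimethoxy-3-methylbenzene, via arylmagnesium bromide 28 (not isolated)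
Conditions: Mg, THF, 65 °C; then 27, CuI (5 mol %), THF, −20 → 0 °C
Reagents that add atoms: none
Why: CuI-catalysed SN2 allylic substitution of the primary bromide by the aryl Grignard reagent forms the aryl–CH2 bond and keeps the Z iodoalkene.

Step 15
Reactants: 20 (1R,5R,7S)-6-(3-hydroxy-3-methylbut-1-yn-1-yl)-1,5-dimethyl-7-[(2S)-oxiran-2-yl]bicyclo[3.2.0]heptan-6-ol; 29 1-[(2Z)-3-iodobut-2-en-1-yl]-2,5-dimethoxy-3-methylbenzene
Product: 32 (1R,5R,7S)-7-[(1R,3Z)-5-(2,5-dimethoxy-3-methylphenyl)-1-hydroxy-3-methylpent-3-en-1-yl]-6-(3-hydroxy-3-methylbut-1-yn-1-yl)-1,5-dimethylbicyclo[3.2.0]heptan-6-ol, via alkenyllithium 30 (not isolated), via alkenylmagnesium bromide 31 (not isolated)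
Conditions: 29, t-BuLi (2 equiv), Et2O, −78 °C; MgBr2·OEt2, −78 → −30 °C; CuI (10 mol %); then 20 pre-treated with MeMgBr (2 equiv), THF, −30 → 0 °C; aq. NH4Cl
Reagents that add atoms: none
Why: Iodine–lithium exchange with retention of alkene geometry, transmetalation to magnesium and CuI-catalysed opening of the terminal epoxide at its CH2 end join the two halves and give the Z trisubstituted alkene, the tertiary alcohols being masked beforehand as magnesium alkoxides.

Step 16
Reactants: 32 (1R,5R,7S)-7-[(1R,3Z)-5-(2,5-dimethoxy-3-methylphenyl)-1-hydroxy-3-methylpent-3-en-1-yl]-6-(3-hydroxy-3-methylbut-1-yn-1-yl)-1,5-dimethylbicyclo[3.2.0]heptan-6-ol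
Product: 33 (1R,5R,7S)-7-[(1R,3Z)-5-(2,5-dimethoxy-3-methylphenyl)-1-hydroxy-3-methylpent-3-en-1-yl]-6-[(1E)-3-hydroxy-3-methylbut-1-en-1-yl]-1,5-dimethylbicyclo[3.2.0]heptan-6-ol
Conditions: LiAlH4, THF, 65 °C; H2O, aq. NaOH
Reagents that add atoms: none
Why: Alkoxide-directed trans-hydroalumination of the propargylic 1,4-diol and protonolysis give the E alkene, with the isolated alkenes and aryl ethers inert.

Step 17
Reactants: 33 (1R,5R,7S)-7-[(1R,3Z)-5-(2,5-dimethoxy-3-methylphenyl)-1-hydroxy-3-methylpent-3-en-1-yl]-6-[(1E)-3-hydroxy-3-methylbut-1-en-1-yl]-1,5-dimethylbicyclo[3.2.0]heptan-6-ol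
Product: 35 (2E)-1-[(1R,2R)-2-[(4Z)-6-(2,5-dimethoxy-3-methylphenyl)-4-methyl-2-oxohex-4-en-1-yl]-1,2-dimethylcyclopentyl]-4-hydroxy-4-methylpent-2-en-1-one, via cyclobutanol ketone 34 (not isolated)
Conditions: Dess–Martin periodinane, pyridine, CH2Cl2, 0 → 25 °C
Reagents that add atoms: none
Why: Dess–Martin oxidation of the only secondary alcohol gives a β-hydroxy ketone whose strained cyclobutanol opens by retro-aldol (de Mayo-type) fragmentation, releasing the enone and the β,γ-unsaturated ketone without touching the quaternary centres.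

Step 18
Reactants: 35 (2E)-1-[(1R,2R)-2-[(4Z)-6-(2,5-dimethoxy-3-methylphenyl)-4-methyl-2-oxohex-4-en-1-yl]-1,2-dimethylcyclopentyl]-4-hydroxy-4-methylpent-2-en-1-one
Product: 37 (2E)-1-[(1R,2R)-2-[(4Z)-6-(2,5-dihydroxy-3-methylphenyl)-4-methyl-2-oxohex-4-en-1-yl]-1,2-dimethylcyclopentyl]-4-hydroxy-4-methylpent-2-en-1-one, via quinone 36 (not isolated)
Conditions: (NH4)2Ce(NO3)6, MeCN/H2O, 0 °C; then aq. Na2S2O4, EtOAc, 25 °C
Reagents that add atoms: water, O
Why: Oxidative demethylation of the 1,4-dimethoxyarene gives the quinone and dithionite reduction gives the hydroquinone, neither step affecting a stereocentre or the alkene geometries.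

**Compound list**
1 | (R)-2,2-dimethyl-1,3-dioxolane-4-carbaldehyde | CC1(C)OC[C@@H](O1)C=O | starting material
2 | isopropenylmagnesium bromide | CC(=C)[Mg]Br | starting material
3 | (1RS)-1-[(4R)-2,2-dimethyl-1,3-dioxolan-4-yl]-2-methylprop-2-en-1-ol | CC1(C)OC[C@@H](O1)C(O)C(C)=C | intermediate
4 | triethyl orthoacetate | CCOC(C)(OCC)OCC | starting material
5 | (4R)-4-{1-[(1-ethoxyethenyl)oxy]-2-methylprop-2-en-1-yl}-2,2-dimethyl-1,3-dioxolane | CCOC(=C)OC(C(C)=C)[C@H]1COC(C)(C)O1 | intermediate (not isolated)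
6 | ethyl (4E)-5-[(4S)-2,2-dimethyl-1,3-dioxolan-4-yl]-4-methylpent-4-enoate | CCOC(=O)CC/C(C)=C/[C@H]1COC(C)(C)O1 | intermediate
7 | (4E)-5-[(4S)-2,2-dimethyl-1,3-dioxolan-4-yl]-4-methylpent-4-en-1-ol | OCCC/C(C)=C/[C@H]1COC(C)(C)O1 | intermediate
8 | (4S)-4-[(1E)-5-iodo-2-methylpent-1-en-1-yl]-2,2-dimethyl-1,3-dioxolane | ICCC/C(C)=C/[C@H]1COC(C)(C)O1 | intermediate
9 | propanoic acid | CCC(O)=O | starting material
10 | dilithium prop-1-ene-1,1-diolate (propanoate dianion) | [Li+].[Li+].CC=C([O-])[O-] | intermediate (not isolated)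
11 | (2RS,6E)-7-[(4S)-2,2-dimethyl-1,3-dioxolan-4-yl]-2,6-dimethylhept-6-enoic acid | CC(CCC/C(C)=C/[C@H]1COC(C)(C)O1)C(O)=O | intermediate
12 | (2RS,6E)-7-[(4S)-2,2-dimethyl-1,3-dioxolan-4-yl]-2,6-dimethylhept-6-enoyl chloride | CC(CCC/C(C)=C/[C@H]1COC(C)(C)O1)C(Cl)=O | intermediate (not isolated)
13 | (6E)-7-[(4S)-2,2-dimethyl-1,3-dioxolan-4-yl]-2,6-dimethylhepta-1,6-dien-1-one (ketene) | CC(CCC/C(C)=C/[C@H]1COC(C)(C)O1)=C=O | intermediate (not isolated)
14 | (1R,5R,7S)-7-[(4S)-2,2-dimethyl-1,3-dioxolan-4-yl]-1,5-dimethylbicyclo[3.2.0]heptan-6-one | CC1(C)OC[C@@H](O1)[C@@H]2[C@@]3(C)CCC[C@@]3(C)C2=O | intermediate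
15 | 2-methylbut-3-yn-2-ol | CC(C)(O)C#C | starting material
16 | dilithium 3-methyl-3-oxidobut-1-yn-1-ide | [Li+].[Li+].CC(C)([O-])C#[C-] | intermediate (not isolated)
17 | (1R,5R,7S)-7-[(4S)-2,2-dimethyl-1,3-dioxolan-4-yl]-6-(3-hydroxy-3-methylbut-1-yn-1-yl)-1,5-dimethylbicyclo[3.2.0]heptan-6-ol (carbinol carbon 6 unassigned) | CC1(C)OC[C@@H](O1)[C@@H]2[C@@]3(C)CCC[C@@]3(C)C2(O)C#CC(C)(C)O | intermediate
18 | (1S)-1-[(1R,5R,7S)-6-hydroxy-6-(3-hydroxy-3-methylbut-1-yn-1-yl)-1,5-dimethylbicyclo[3.2.0]heptan-7-yl]ethane-1,2-diol | OC[C@@H](O)[C@@H]1[C@@]2(C)CCC[C@@]2(C)C1(O)C#CC(C)(C)O | intermediate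
19 | (2S)-2-hydroxy-2-[(1R,5R,7S)-6-hydroxy-6-(3-hydroxy-3-methylbut-1-yn-1-yl)-1,5-dimethylbicyclo[3.2.0]heptan-7-yl]ethyl 4-methylbenzenesulfonate | Cc1ccc(cc1)S(=O)(=O)OC[C@@H](O)[C@@H]2[C@@]3(C)CCC[C@@]3(C)C2(O)C#CC(C)(C)O | intermediate (not isolated)
20 | (1R,5R,7S)-6-(3-hydroxy-3-methylbut-1-yn-1-yl)-1,5-dimethyl-7-[(2S)-oxiran-2-yl]bicyclo[3.2.0]heptan-6-ol | C1O[C@H]1[C@@H]2[C@@]3(C)CCC[C@@]3(C)C2(O)C#CC(C)(C)O | intermediate
21 | 4-methoxy-2-methylphenol | COc1ccc(O)c(C)c1 | starting material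
22 | 2-bromo-4-methoxy-6-methylphenol | COc1cc(C)c(O)c(Br)c1 | intermediate
23 | 1-bromo-2,5-dimethoxy-3-methylbenzene | COc1cc(C)c(OC)c(Br)c1 | intermediate
24 | but-2-yn-1-ol | CC#CCO | starting material
25 | sodium 2,2-bis(2-methoxyethoxy)-3-methyl-2,5-dihydro-1,2-oxaluminol-2-uide (cyclic vinylalanate) | [Na+].CC1=CCO[Al-]1(OCCOC)OCCOC | intermediate (not isolated)
26 | (2Z)-3-iodobut-2-en-1-ol | C/C(I)=C/CO | intermediate
27 | (2Z)-1-bromo-3-iodobut-2-ene | C/C(I)=C/CBr | intermediate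
28 | (2,5-dimethoxy-3-methylphenyl)magnesium bromide | COc1cc(C)c(OC)c([Mg]Br)c1 | intermediate (not isolated)
29 | 1-[(2Z)-3-iodobut-2-en-1-yl]-2,5-dimethoxy-3-methylbenzene | C/C(I)=C/Cc1cc(OC)cc(C)c1OC | intermediate
30 | [4-(2,5-dimethoxy-3-methylphenyl)but-2-en-2-yl]lithium, Li cis to the CH2Ar group | C/C([Li])=C/Cc1cc(OC)cc(C)c1OC | intermediate (not isolated)
31 | [(2Z)-4-(2,5-dimethoxy-3-methylphenyl)but-2-en-2-yl]magnesium bromide | C/C([Mg]Br)=C/Cc1cc(OC)cc(C)c1OC | intermediate (not isolated)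
32 | (1R,5R,7S)-7-[(1R,3Z)-5-(2,5-dimethoxy-3-methylphenyl)-1-hydroxy-3-methylpent-3-en-1-yl]-6-(3-hydroxy-3-methylbut-1-yn-1-yl)-1,5-dimethylbicyclo[3.2.0]heptan-6-ol | C/C(=C/Cc1cc(OC)cc(C)c1OC)C[C@@H](O)[C@@H]1[C@@]2(C)CCC[C@@]2(C)C1(O)C#CC(C)(C)O | intermediate
33 | (1R,5R,7S)-7-[(1R,3Z)-5-(2,5-dimethoxy-3-methylphenyl)-1-hydroxy-3-methylpent-3-en-1-yl]-6-[(1E)-3-hydroxy-3-methylbut-1-en-1-yl]-1,5-dimethylbicyclo[3.2.0]heptan-6-ol | C/C(=C/Cc1cc(OC)cc(C)c1OC)C[C@@H](O)[C@@H]1[C@@]2(C)CCC[C@@]2(C)C1(O)/C=C/C(C)(C)O | intermediate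
34 | (3Z)-5-(2,5-dimethoxy-3-methylphenyl)-1-[(1R,5R,7R)-6-hydroxy-6-[(1E)-3-hydroxy-3-methylbut-1-en-1-yl]-1,5-dimethylbicyclo[3.2.0]heptan-7-yl]-3-methylpent-3-en-1-one | C/C(=C/Cc1cc(OC)cc(C)c1OC)CC(=O)[C@@H]1[C@@]2(C)CCC[C@@]2(C)C1(O)/C=C/C(C)(C)O | intermediate (not isolated)
35 | (2E)-1-[(1R,2R)-2-[(4Z)-6-(2,5-dimethoxy-3-methylphenyl)-4-methyl-2-oxohex-4-en-1-yl]-1,2-dimethylcyclopentyl]-4-hydroxy-4-methylpent-2-en-1-one | C/C(=C/Cc1cc(OC)cc(C)c1OC)CC(=O)C[C@@]1(C)CCC[C@@]1(C)C(=O)/C=C/C(C)(C)O | intermediate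
36 | 2-[(2Z)-6-[(1R,2R)-2-[(2E)-4-hydroxy-4-methylpent-2-enoyl]-1,2-dimethylcyclopentyl]-3-methyl-5-oxohex-2-en-1-yl]-6-methylcyclohexa-2,5-diene-1,4-dione | C/C(=C/CC1=CC(=O)C=C(C)C1=O)CC(=O)C[C@@]1(C)CCC[C@@]1(C)C(=O)/C=C/C(C)(C)O | intermediate (not isolated)
37 | (2E)-1-[(1R,2R)-2-[(4Z)-6-(2,5-dihydroxy-3-methylphenyl)-4-methyl-2-oxohex-4-en-1-yl]-1,2-dimethylcyclopentyl]-4-hydroxy-4-methylpent-2-en-1-one | C/C(=C/Cc1cc(O)cc(C)c1O)CC(=O)C[C@@]1(C)CCC[C@@]1(C)C(=O)/C=C/C(C)(C)O | target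

**Totals**
Total step count: 18. Longest linear sequence: 13 steps (steps 1–9, then 15–18); the aryl side-chain piece (steps 10–14) joins at step 15.

**Three steps most likely to fail**

Step 6. A methyl(alkyl)ketene may dimerise or add slowly to an alkene that carries an allylic oxygen, and the face selectivity may be modest. The fallback sets out from 11 and returns at 14. Acyl chloride 12 is quenched with Me2NH to give the N,N-dimethylamide F1. Tf2O and 2,4,6-trimethylpyridine in ClCH2CH2Cl at 80 °C convert it into the keteniminium triflate F2, a much stronger electrophile than the ketene. Its cationic intramolecular [2+2] cycloaddition to the same alkene gives the cyclobutaniminium triflate F3, and aqueous NaHCO3 hydrolysis gives 14. The facial isomers are again diastereomers and are separated at 14.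

Step 15. A precious alkenyl Grignard reagent has to open an epoxide in a molecule with two free tertiary alcohols and an internal alkyne. The fallback sets out from 18 and returns at 32. I2, PPh3 and imidazole convert the primary hydroxyl of 18 into the primary iodide F4. F4 is joined directly to 29 by NiI2/4,4'-di-tert-butyl-2,2'-bipyridine-catalysed reductive cross-electrophile coupling with Mn powder in DMPU at 25 °C. This needs no carbanion, no epoxide and no strong base, tolerates the free hydroxyls and keeps the Z geometry.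

Step 16. Hot LiAlH4 on a hindered bis-tertiary propargylic diol may give allene or incomplete reduction. The fallback sets out from 32 and returns at 33. [Cp*Ru(MeCN)3]PF6-catalysed trans-hydrosilylation with (EtO)3SiH in CH2Cl2 gives the vinylsilane F5 (either regioisomer serves). Protodesilylation with Bu4NF and CuI in THF then gives the E alkene 33.

**Further compounds**
F1 | step 6 | (2RS,6E)-7-[(4S)-2,2-dimethyl-1,3-dioxolan-4-yl]-N,N,2,6-tetramethylhept-6-enamide | CC(CCC/C(C)=C/[C@H]1COC(C)(C)O1)C(=O)N(C)C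
F2 | step 6 | N-[(6E)-7-[(4S)-2,2-dimethyl-1,3-dioxolan-4-yl]-2,6-dimethylhepta-1,6-dien-1-ylidene]-N-methylmethanaminium trifluoromethanesulfonate | C[N+](C)=C=C(C)CCC/C(C)=C/[C@H]1COC(C)(C)O1.[O-]S(=O)(=O)C(F)(F)F
F3 | step 6 | N-[(1R,5R,7R)-7-[(4S)-2,2-dimethyl-1,3-dioxolan-4-yl]-1,5-dimethylbicyclo[3.2.0]heptan-6-ylidene]-N-methylmethanaminium trifluoromethanesulfonate | CC1(C)OC[C@@H](O1)[C@@H]2[C@@]3(C)CCC[C@@]3(C)C2=[N+](C)C.[O-]S(=O)(=O)C(F)(F)F
F4 | step 15 | (1R,5R,7S)-7-[(1S)-1-hydroxy-2-iodoethyl]-6-(3-hydroxy-3-methylbut-1-yn-1-yl)-1,5-dimethylbicyclo[3.2.0]heptan-6-ol | IC[C@@H](O)[C@@H]1[C@@]2(C)CCC[C@@]2(C)C1(O)C#CC(C)(C)O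
F5 | step 16 | (1R,5R,7S)-7-[(1R,3Z)-5-(2,5-dimethoxy-3-methylphenyl)-1-hydroxy-3-methylpent-3-en-1-yl]-6-[(1Z)-3-hydroxy-3-methyl-2-(triethoxysilyl)but-1-en-1-yl]-1,5-dimethylbicyclo[3.2.0]heptan-6-ol | C/C(=C/Cc1cc(OC)cc(C)c1OC)C[C@@H](O)[C@@H]1[C@@]2(C)CCC[C@@]2(C)C1(O)/C=C([Si](OCC)(OCC)OCC)/C(C)(C)O
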